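Slow growth of chain length was what struck me in the earlier runs, and two numbers seemed not to go together. By 25.0 h the grey run had turned 76 % of its first end groups into links, which is 0.0380 M of links on U = 48.8 mM of monomer units charged, yet its chains averaged 4.52 units.

| setting | grey | violet | amber | flask |
|---|---|---|---|---|
| first end groups | 0.050 M | 0.050 M | 0.050 M | 0.050 M |
| second end groups | 0.0475 M | 0.0475 M | 0.071 M | 0.0475 M |
| one-sided end groups | 0.70 mM | 1.1 mM | 0.50 mM | 0.500 mM |
| protic impurity | 1 mM | 1 mM | 1 mM | 1.00 mM |
| remark | run made earlier | run made earlier | run made earlier |  |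
| time |  |  |  | 30 h |

| run | time / h | links / % | first end groups / % |
|---|---|---|---|
| grey | 2.00 | 24 | 70 |
| grey | 3.00 | 33 | 69 |
| grey | 4.00 | 33 | 60 |
| grey | 6.00 | 48 | 49 |
| grey | 10.0 | 61 | 41 |
| grey | 15.0 | 68 | 30 |
| grey | 25.0 | 76 | 23 |
| violet | 1.33 | 15 | 79 |
| violet | 4.00 | 32 | 62 |
| violet | 6.00 | 46 | 50 |
| violet | 10.0 | 55 | 37 |
| violet | 15.0 | 65 | 26 |
| violet | 20.0 | 72 | 24 |
| violet | 25.0 | 71 | 21 |
| amber | 2.00 | 33 | 69 |
| amber | 6.00 | 56 | 36 |
| amber | 12.0 | 82 | 17 |
| amber | 15.0 | 84 | 12 |
| amber | 25.0 | 91 | 1 |

(each reading ± 2 percentage points)

- each monomer carries two end groups and one-sided end groups one, which caps an end: a chain counts once for every two ends that are left, dead ends included; the units are half of the end groups of the two monomers charged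
- the numbers in the tables scatter with a standard deviation of 2 percentage points

* whether the average number of monomer units in a chain (unreacted monomers counted as chains of one) reaches 20 by 30 h (yes / no)
* average number of monomer units in a chain (unreacted monomers counted as chains of one) at 30 h

I cleared this up by counting. With U of units charged and L of links (0.0380 M in that reading), each link removes one chain, so the average length is U/(U−L). Length therefore comes late, at the top of the conversion. If impurity and cap each take one first end group, the second end groups are the limiting reagent (0.0475 M against 0.0485 M), and L = 0.0475 M would give 39.0 units.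

Nearly balanced ends pair at a rate k times the square of their concentration. So after n lifetimes τ = one over (k times the charge of second end groups), the fraction of second end groups left is one over (one plus n). The grey reading leaves 20.0 %, which gives 4.00 lifetimes and τ = 6.25 h. For the flask at 30 h I counted 4.80 lifetimes, so L = 0.0393 M and the length is 5.16, short of 20.

The forecast, which called the flask “nearly balanced”, gave 5.4 units and answered no; my figure of 5.16 was lower.

The flask gave 5.22 units, and the answer was no.

    first end groups + protic impurity → quenched substrate (k = 0.0170 M⁻¹ s⁻¹)
    first end groups + one-sided end groups → capped ends (k = 0.149 M⁻¹ s⁻¹)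
    first end groups + second end groups → links (k = 8.85 × 10⁻⁴ M⁻¹ s⁻¹)

My 4.80 lifetimes left 17.2 % of the second end groups, and the flask held 17.0 % at 30.0 h. The neighbouring flask, left until 72.0 h, has 11.5 lifetimes on the same τ, which leaves 7.99 % of its second end groups and gives 9.67 units. That neighbour actually held 7.4 % of its second end groups, with links at 88.0 % and chains of 10.2 units.

All runs are simulated on assumed constants; the scatter is artificial.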